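**Retrosynthetic overview**
- Target ⇒ octadecyl 2,3-bis(benzyloxy)benzoate (O-debenzylation) ⇒ 2,3-bis(benzyloxy)benzoic acid + octadecan-1-ol (ester C–O bond).
- Octadecan-1-ol ⇒ ethyl octadecanoate ⇒ ethyl (E)-octadec-2-enoate ⇒ ethyl 3-hydroxyoctadecanoate.
- Key C–C disconnection at C2–C3 of the C18 chain: intermolecular aldol addition of the lithium enolate of ethyl acetate to hexadecanal (made from hexadecan-1-ol).
- Acid fragment from 2,3-dihydroxybenzoic acid by perbenzylation, then saponification.
- No ring is formed; the benzene ring is bought intact.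

Assumption: the target has no stereocentre and no stereogenic double bond, so it is a single achiral compound; the carbinol centre made in step 2 is racemic and is erased in step 3.

**Route**

Step 1
Reactants: 1 hexadecan-1-ol
Product: 2 hexadecanal
Conditions: TEMPO (10 mol%), PhI(OAc)2 (1.1 eq), CH2Cl2, rt; use fresh
Reagents that add atoms: none
Why: TEMPO/oxoammonium-catalysed oxidation of a primary alcohol stops cleanly at the aldehyde under anhydrous conditions.

Step 2
Reactants: 2 hexadecanal; 3 ethyl acetate
Product: 5 racemic ethyl 3-hydroxyoctadecanoate, via ethyl acetate lithium enolate 4 (not isolated)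
Conditions: LDA (commercial solution, 1.1 eq), THF, −78 °C, add 3, 30 min; then 2 in THF, −78 °C; AcOH quench at −78 °C
Reagents that add atoms: none
Why: Directed intermolecular aldol addition of a preformed ester lithium enolate to an aliphatic aldehyde forms the C2–C3 bond; the new carbinol centre is racemic and is removed in step 3.

Step 3
Reactants: 5 racemic ethyl 3-hydroxyoctadecanoate
Product: 7 ethyl (E)-octadec-2-enoate, via ethyl 3-(mesyloxy)octadecanoate 6 (not isolated)
Conditions: MsCl (1.3 eq), Et3N (1.5 eq), CH2Cl2, 0 °C; then DBU (2.5 eq), rt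
Reagents that add atoms: none
Why: Mesylation followed by E1cB elimination of the β-mesyloxy ester gives the conjugated (E)-enoate; alkene geometry and position are irrelevant because step 4 saturates it.

Step 4
Reactants: 7 ethyl (E)-octadec-2-enoate
Product: 8 ethyl octadecanoate
Conditions: H2 (1 atm), 10% Pd/C, EtOAc, rt
Reagents that add atoms: none
Why: Heterogeneous catalytic hydrogenation of a disubstituted conjugated alkene is quantitative and leaves the ester untouched.

Step 5
Reactants: 8 ethyl octadecanoate
Product: 9 octadecan-1-ol
Conditions: LiAlH4, THF, 0 °C → rt; Fieser work-up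
Reagents that add atoms: none
Why: Hydride reduction of a simple saturated ester to the primary alcohol, with no other functional group present.

Step 6
Reactants: 10 2,3-dihydroxybenzoic acid
Product: 11 benzyl 2,3-bis(benzyloxy)benzoate
Conditions: BnBr (3.5 eq), K2CO3 (4 eq), DMF, 60 °C
Reagents that add atoms: benzyl bromide, BrCc1ccccc1
Why: Williamson O-alkylation of both phenoxides and the carboxylate with a reactive benzylic halide in a dipolar aprotic solvent goes to the tribenzyl compound.

Step 7
Reactants: 11 benzyl 2,3-bis(benzyloxy)benzoate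
Product: 12 2,3-bis(benzyloxy)benzoic acid
Conditions: KOH, MeOH/THF/H2O, reflux; then 1 M HCl to pH 2
Reagents that add atoms: potassium hydroxide, [K+].[OH-]
Why: Saponification (BAc2) cleaves only the benzyl ester, the aryl benzyl ethers being inert to base.

Step 8
Reactants: 12 2,3-bis(benzyloxy)benzoic acid; 9 octadecan-1-ol
Product: 13 octadecyl 2,3-bis(benzyloxy)benzoate
Conditions: DCC (1.2 eq), DMAP (0.2 eq), CH2Cl2, 0 °C → rt; filter, chromatograph
Reagents that add atoms: none
Why: Steglich esterification of an unhindered primary alcohol, with DMAP acyl transfer suppressing N-acylurea formation; the protected catechol cannot compete as a nucleophile.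

Step 9
Reactants: 13 octadecyl 2,3-bis(benzyloxy)benzoate
Product: 14 octadecyl 2,3-dihydroxybenzoate (Gentiside E)
Conditions: H2 (1 atm), 10% Pd/C, EtOAc/EtOH 1:1, rt; filter under N2
Reagents that add atoms: none
Why: Catalytic hydrogenolysis removes both benzyl ethers while the saturated alkyl ester and the arene stay intact.

**Compound list**

1 | hexadecan-1-ol | CCCCCCCCCCCCCCCCO | starting material
2 | hexadecanal | CCCCCCCCCCCCCCCC=O | intermediate
3 | ethyl acetate | CC(=O)OCC | starting material
4 | ethyl acetate lithium enolate (not isolated) | [Li]OC(=C)OCC | intermediate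
5 | ethyl 3-hydroxyoctadecanoate (racemic) | CCCCCCCCCCCCCCCC(O)CC(=O)OCC | intermediate
6 | ethyl 3-(methylsulfonyloxy)octadecanoate (racemic, not isolated) | CCCCCCCCCCCCCCCC(OS(C)(=O)=O)CC(=O)OCC | intermediate
7 | ethyl (E)-octadec-2-enoate | CCCCCCCCCCCCCCC/C=C/C(=O)OCC | intermediate
8 | ethyl octadecanoate | CCCCCCCCCCCCCCCCCC(=O)OCC | intermediate
9 | octadecan-1-ol | CCCCCCCCCCCCCCCCCCO | intermediate
10 | 2,3-dihydroxybenzoic acid | OC(=O)c1cccc(O)c1O | starting material
11 | benzyl 2,3-bis(benzyloxy)benzoate | O=C(OCc1ccccc1)c1cccc(OCc2ccccc2)c1OCc1ccccc1 | intermediate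
12 | 2,3-bis(benzyloxy)benzoic acid | OC(=O)c1cccc(OCc2ccccc2)c1OCc1ccccc1 | intermediate
13 | octadecyl 2,3-bis(benzyloxy)benzoate | CCCCCCCCCCCCCCCCCCOC(=O)c1cccc(OCc2ccccc2)c1OCc1ccccc1 | intermediate
14 | octadecyl 2,3-dihydroxybenzoate (Gentiside E, achiral) | CCCCCCCCCCCCCCCCCCOC(=O)c1cccc(O)c1O | target

**Totals**

Total step count: 9. Longest linear sequence: 7 steps (steps 1, 2, 3, 4, 5, 8, 9); the arene branch (steps 6, 7) joins at step 8.

**Steps most likely to fail, with fallbacks**

Step 2 (aldol). Hexadecanal is waxy, poorly soluble at −78 °C and prone to trimerisation and self-aldol, and the aldolate can revert. The fallback sets out from 2 and uses a Knoevenagel–Doebner condensation with malonic acid (pyridine, cat. piperidine, 90 °C). The aldol adduct 2-(1-hydroxyhexadecyl)propanedioic acid F1 forms in the flask and loses carbon dioxide and water there to give (E)-octadec-2-enoic acid F2; any β,γ-isomer does not matter. Hydrogenation (H2, Pd/C, EtOAc) gives octadecanoic acid F3, and LiAlH4 in THF reduces it to octadecan-1-ol, so the fallback comes back to the route at 9.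

Step 3 (mesylation/elimination). Elimination may stall at the mesylate or give hard-to-separate mixtures. The fallback sets out from 5 and removes the hydroxyl by Barton–McCombie deoxygenation instead. PhOC(S)Cl, pyridine and DMAP in CH2Cl2 give ethyl 3-[(phenoxycarbonothioyl)oxy]octadecanoate F4. Bu3SnH with AIBN in toluene at 110 °C then gives ethyl octadecanoate, so the fallback comes back at 8 and makes 7 and step 4 unnecessary.

Step 8 (Steglich esterification). The ortho-substituted acid may divert to the N-acylurea, and the waxy alcohol reacts sluggishly. The fallback sets out from 9 and reverses the roles of the partners. MsCl and Et3N in CH2Cl2 at 0 °C convert 9 into octadecyl methanesulfonate F5. The caesium carboxylate of 12 (Cs2CO3, cat. Bu4NI, DMF, 60 °C) is then O-alkylated with it in an SN2 reaction, and the fallback comes back at 13.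

**Further compounds**

F1 | step 2 | 2-(1-hydroxyhexadecyl)propanedioic acid (racemic, not isolated) | CCCCCCCCCCCCCCCC(O)C(C(=O)O)C(=O)O
F2 | step 2 | (E)-octadec-2-enoic acid | CCCCCCCCCCCCCCC/C=C/C(=O)O
F3 | step 2 | octadecanoic acid | CCCCCCCCCCCCCCCCCC(=O)O
F4 | step 3 | ethyl 3-[(phenoxycarbonothioyl)oxy]octadecanoate (racemic) | CCCCCCCCCCCCCCCC(OC(=S)Oc1ccccc1)CC(=O)OCC
F5 | step 8 | octadecyl methanesulfonate | CCCCCCCCCCCCCCCCCCOS(C)(=O)=O
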